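The route cuts the C3=C4 double bond of the furan-2(5H)-one ring (O1, C2 stereocentre, C3 carboxyl-bearing, C4 methyl-bearing, C5 lactone carbonyl). Because C3 carries the carboxyl group it can be the ketone of an α-keto ester, stored until needed as a diazo group. Because C4 is α to the lactone carbonyl it can carry a phosphonate, and the O1–C5 ester is the tether. In one flask, dimethyldioxirane turns the diazo carbon into the keto carbon and a mild LiCl/amine Horner–Wadsworth–Emmons closure forms the tetrasubstituted alkene and the ring. The precursor is an acyclic α-diazo-β-acyloxy ester made by an enantioselective diazoacetate aldol, which also sets C2.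

Key step: step 5

Assumption: the sense of induction of the magnesium–ProPhenol aldol for this aldehyde is not taken as known; the commercial ligand antipode that gives the (3S)-alcohol is used, to be identified on the first run by Mosher ester analysis.

Step 1
Reactants: 1 ω-pentadecalactone (oxacyclohexadecan-2-one)
Product: 3 16-hydroxyhexadecan-2-one, via Weinreb amide 2 (not isolated)
Conditions: MeNH(OMe)·HCl, iPrMgCl, THF, −20 °C; then MeMgBr, 0 °C to rt; aq. NH4Cl
Reagents that add atoms: methylmagnesium bromide, C[Mg]Br
Why: The magnesium amide opens the lactone to the Weinreb amide and the Grignard reagent then adds once, because the chelated tetrahedral intermediate survives until work-up (Weinreb ketone synthesis), so the methyl ketone and the free primary alcohol should result.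

Step 2
Reactants: 3 16-hydroxyhexadecan-2-one
Product: 4 15-oxohexadecanal
Conditions: TEMPO (cat.), PhI(OAc)2, CH2Cl2, rt
Reagents that add atoms: none
Why: The oxoammonium (TEMPO) oxidation is selective for the primary alcohol and should stop at the aldehyde without touching the methyl ketone.

Step 3
Reactants: 4 15-oxohexadecanal; 5 tert-butyl diazoacetate
Product: 6 tert-butyl (3S)-2-diazo-3-hydroxy-17-oxooctadecanoate
Conditions: ProPhenol (antipode giving 3S, 5 mol%), nBu2Mg (10 mol%), cis-cyclopentane-1,2-diol (5 mol%), THF, −20 °C
Reagents that add atoms: none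
Why: In this catalytic enantioselective direct aldol addition of a diazo ester, the dinuclear magnesium–ProPhenol catalyst deprotonates the diazoacetate and delivers it to one face of the aldehyde, which should react in preference to the less electrophilic methyl ketone, so that the C3 carbinol centre is set as S under catalyst control.

Step 4
Reactants: 6 tert-butyl (3S)-2-diazo-3-hydroxy-17-oxooctadecanoate; 7 2-(diethoxyphosphoryl)propanoic acid
Product: 8 tert-butyl (3S)-2-diazo-3-{[2-(diethoxyphosphoryl)propanoyl]oxy}-17-oxooctadecanoate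
Conditions: DCC, DMAP (cat.), CH2Cl2, 0 °C to rt
Reagents that add atoms: none
Why: Steglich esterification acylates the secondary alcohol with retention at C3 under buffered conditions that the acceptor-stabilised diazo ester should tolerate; the epimeric phosphonate carbon is of no consequence because it becomes sp2 in step 5.

Step 5
Reactants: 8 tert-butyl (3S)-2-diazo-3-{[2-(diethoxyphosphoryl)propanoyl]oxy}-17-oxooctadecanoate
Product: 10 tert-butyl (2S)-4-methyl-5-oxo-2-(14-oxopentadecyl)-2,5-dihydrofuran-3-carboxylate, via keto ester 9 (not isolated)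
Conditions: DMDO, acetone, 0 °C; evaporate from PhMe; LiCl, iPr2NEt, MeCN, 0 °C to rt
Reagents that add atoms: none
Why: Dimethyldioxirane transfers oxygen to the nucleophilic diazo carbon with loss of N2, unmasking the chain C2 ketone (the future ring C3) as part of the strongly electrophilic α-keto ester 9; LiCl and iPr2NEt then form the lithium-chelated phosphonate carbanion at the future C4, which adds to that ketone and collapses through the oxaphosphetane with loss of diethyl phosphate, so the oxygen brought in by the dioxirane leaves again. The closest known reaction types are the dioxirane oxidation of α-diazo esters to α-keto esters and the intramolecular Horner–Wadsworth–Emmons synthesis of butenolides from α-acyloxy ketones under Masamune–Roush conditions. The furan-2(5H)-one ring (O1, C2, C3, C4, C5) closes by 5-exo-trig attack of the C4 carbanion on the C3 carbonyl with the O1–C5 ester as tether, and the ring fixes the geometry of the tetrasubstituted C3=C4 alkene. No new stereocentre is formed; the C2 centre from step 3 is α to the ketone in 9 and must not enolise, which the weak amine base, the low temperature and the speed of a five-ring closure onto a 1,2-dicarbonyl are meant to secure. Chemoselectivity for the α-keto carbonyl over the tert-butyl ester and the remote methyl ketone should follow from its higher electrophilicity and from proximity.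

Step 6
Reactants: 10 tert-butyl (2S)-4-methyl-5-oxo-2-(14-oxopentadecyl)-2,5-dihydrofuran-3-carboxylate
Product: 11 (2S)-4-methyl-5-oxo-2-(14-oxopentadecyl)-2,5-dihydrofuran-3-carboxylic acid
Conditions: TFA, CH2Cl2, 0 °C to rt
Reagents that add atoms: none
Why: Acidolysis of the tert-butyl ester (E1 loss of the tert-butyl cation as 2-methylpropene) should free the acid without touching the lactone, the ketone or the C2 centre, which is not labile under acid.

Compound list
1 | ω-pentadecalactone (oxacyclohexadecan-2-one) | O=C1CCCCCCCCCCCCCCO1 | starting material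
2 | 15-hydroxy-N-methoxy-N-methylpentadecanamide (Weinreb amide, present as its magnesium alkoxide) | CON(C)C(=O)CCCCCCCCCCCCCCO | intermediate
3 | 16-hydroxyhexadecan-2-one | CC(=O)CCCCCCCCCCCCCCO | intermediate
4 | 15-oxohexadecanal | CC(=O)CCCCCCCCCCCCCC=O | intermediate
5 | tert-butyl diazoacetate | [N-]=[N+]=CC(=O)OC(C)(C)C | starting material
6 | tert-butyl (3S)-2-diazo-3-hydroxy-17-oxooctadecanoate | CC(=O)CCCCCCCCCCCCC[C@H](O)C(=[N+]=[N-])C(=O)OC(C)(C)C | intermediate
7 | 2-(diethoxyphosphoryl)propanoic acid (racemic) | CCOP(=O)(OCC)C(C)C(=O)O | starting material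
8 | tert-butyl (3S)-2-diazo-3-{[2-(diethoxyphosphoryl)propanoyl]oxy}-17-oxooctadecanoate (both epimers at the phosphonate carbon) | CC(=O)CCCCCCCCCCCCC[C@H](OC(=O)C(C)P(=O)(OCC)OCC)C(=[N+]=[N-])C(=O)OC(C)(C)C | intermediate
9 | tert-butyl (3S)-3-{[2-(diethoxyphosphoryl)propanoyl]oxy}-2,17-dioxooctadecanoate (keto ester) | CC(=O)CCCCCCCCCCCCC[C@H](OC(=O)C(C)P(=O)(OCC)OCC)C(=O)C(=O)OC(C)(C)C | intermediate
10 | tert-butyl (2S)-4-methyl-5-oxo-2-(14-oxopentadecyl)-2,5-dihydrofuran-3-carboxylate | CC(=O)CCCCCCCCCCCCC[C@@H]1OC(=O)C(C)=C1C(=O)OC(C)(C)C | intermediate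
11 | (2S)-4-methyl-5-oxo-2-(14-oxopentadecyl)-2,5-dihydrofuran-3-carboxylic acid | CC(=O)CCCCCCCCCCCCC[C@@H]1OC(=O)C(C)=C1C(=O)O | target

Total step count: 6
Longest linear sequence: 6 steps (1 to 11, fully linear)

Steps most likely to fail

Step 5 (key step). The amine/LiCl base may remove the proton at the stereocentre of 9, which is α to the 1,2-dicarbonyl, or the γ-proton of 10, and so erode the configuration; the α-methyl phosphonate carbanion may also add only slowly to the partly hydrated ketone. The fallback makes the same bond without a base, by a reductive aldol closure followed by dehydration. It sets out from 6, which is acylated with 2-bromopropanoyl bromide (2,6-lutidine, CH2Cl2, −20 °C) to tert-butyl (3S)-3-[(2-bromopropanoyl)oxy]-2-diazo-17-oxooctadecanoate F1. DMDO then gives tert-butyl (3S)-3-[(2-bromopropanoyl)oxy]-2,17-dioxooctadecanoate F2. Activated zinc dust in THF at 0 °C forms the non-basic zinc enolate, which adds to the adjacent ketone (intramolecular Reformatsky reaction) to give tert-butyl (2S)-3-hydroxy-4-methyl-5-oxo-2-(14-oxopentadecyl)oxolane-3-carboxylate F3 as a mixture at the two new centres. MsCl/Et3N converts the tertiary alcohol into its mesylate, which is lost by E1cB elimination through the acidic C4–H, and the route is rejoined at 10.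

Step 3. The unbranched aldehyde may give poor facial selectivity, may undergo self-aldol under the magnesium alkoxide catalyst, or the methyl ketone may enter aldol chemistry. The fallback sets the same centre by an amine-catalysed asymmetric Morita–Baylis–Hillman reaction and unmasks the ketone by ozonolysis. It sets out from 4, which reacts with 1,1,1,3,3,3-hexafluoropropan-2-yl acrylate under α-isocupreine catalysis (the quinine-derived pseudoenantiomer of β-isocupreidine, DMF, −55 °C) to give 1,1,1,3,3,3-hexafluoropropan-2-yl (3S)-3-hydroxy-2-methylidene-17-oxooctadecanoate F4. Steglich esterification with 7 gives 1,1,1,3,3,3-hexafluoropropan-2-yl (3S)-3-{[2-(diethoxyphosphoryl)propanoyl]oxy}-2-methylidene-17-oxooctadecanoate F5. Ozonolysis (O3, CH2Cl2, −78 °C; Me2S; volatiles removed) gives 1,1,1,3,3,3-hexafluoropropan-2-yl (3S)-3-{[2-(diethoxyphosphoryl)propanoyl]oxy}-2,17-dioxooctadecanoate F6. LiCl/iPr2NEt in MeCN closes the ring to 1,1,1,3,3,3-hexafluoropropan-2-yl (2S)-4-methyl-5-oxo-2-(14-oxopentadecyl)-2,5-dihydrofuran-3-carboxylate F7. Brief hydrolysis of this activated ester (LiOH, 1 equiv, THF–H2O, 0 °C) returns to the route at 11.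

Step 4. The phosphono acid may protonate the diazo carbon before acyl transfer (loss of N2 and a 1,2-hydride shift), and the hydrogen-bonded alcohol may acylate slowly. The fallback changes the order of events so that no diazo group meets the acid. It sets out from 6, which is oxidised with DMDO (acetone, 0 °C) to tert-butyl (3S)-3-hydroxy-2,17-dioxooctadecanoate F8. This is coupled at once with 7 (DCC, CH2Cl2, −20 °C, only a trace of DMAP), and the route is rejoined at 9, which is closed with LiCl/iPr2NEt as in step 5.

Further compounds
F1 | step 5 | tert-butyl (3S)-3-[(2-bromopropanoyl)oxy]-2-diazo-17-oxooctadecanoate | CC(=O)CCCCCCCCCCCCC[C@H](OC(=O)C(C)Br)C(=[N+]=[N-])C(=O)OC(C)(C)C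
F2 | step 5 | tert-butyl (3S)-3-[(2-bromopropanoyl)oxy]-2,17-dioxooctadecanoate | CC(=O)CCCCCCCCCCCCC[C@H](OC(=O)C(C)Br)C(=O)C(=O)OC(C)(C)C
F3 | step 5 | tert-butyl (2S)-3-hydroxy-4-methyl-5-oxo-2-(14-oxopentadecyl)oxolane-3-carboxylate | CC(=O)CCCCCCCCCCCCC[C@@H]1OC(=O)C(C)C1(O)C(=O)OC(C)(C)C
F4 | step 3 | 1,1,1,3,3,3-hexafluoropropan-2-yl (3S)-3-hydroxy-2-methylidene-17-oxooctadecanoate | CC(=O)CCCCCCCCCCCCC[C@H](O)C(=C)C(=O)OC(C(F)(F)F)C(F)(F)F
F5 | step 3 | 1,1,1,3,3,3-hexafluoropropan-2-yl (3S)-3-{[2-(diethoxyphosphoryl)propanoyl]oxy}-2-methylidene-17-oxooctadecanoate | CC(=O)CCCCCCCCCCCCC[C@H](OC(=O)C(C)P(=O)(OCC)OCC)C(=C)C(=O)OC(C(F)(F)F)C(F)(F)F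
F6 | step 3 | 1,1,1,3,3,3-hexafluoropropan-2-yl (3S)-3-{[2-(diethoxyphosphoryl)propanoyl]oxy}-2,17-dioxooctadecanoate | CC(=O)CCCCCCCCCCCCC[C@H](OC(=O)C(C)P(=O)(OCC)OCC)C(=O)C(=O)OC(C(F)(F)F)C(F)(F)F
F7 | step 3 | 1,1,1,3,3,3-hexafluoropropan-2-yl (2S)-4-methyl-5-oxo-2-(14-oxopentadecyl)-2,5-dihydrofuran-3-carboxylate | CC(=O)CCCCCCCCCCCCC[C@@H]1OC(=O)C(C)=C1C(=O)OC(C(F)(F)F)C(F)(F)F
F8 | step 4 | tert-butyl (3S)-3-hydroxy-2,17-dioxooctadecanoate | CC(=O)CCCCCCCCCCCCC[C@H](O)C(=O)C(=O)OC(C)(C)C
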